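## Retrosynthetic overview

1. Target 15 ⇐ acetylation of hydroxy acid 13 ⇐ Horner–Wadsworth–Emmons two-carbon extension and ester reduction of keto acid 10 (sets 13E).
2. 10 ⇐ oxidative opening of ring C of the tricyclic 7,13-diene 7 at C13=C14. Podocarpane C14 becomes the C17 carboxyl on C8 (Δ7 kept); C13 and its methyl become the side-chain methyl ketone.
3. 7 ⇐ Birch dearomatisation of arene 5, then acid equilibration (key step, sets 9α-H). The six ring carbons of m-xylene end as C8, C9, C11, C12, C13 and C17, its methyls as C7 and C16.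
4. 5 ⇐ enantioselective proton-initiated bicyclisation of 4 (sets C5 and C10) ⇐ m-xylene 1 + geranyl chloride 2.
5. Ring order: ring A, then ring B, in one cascade onto the preformed aromatic ring C; ring C is then dearomatised and cut open.

Assumption: the (R)-ligand in step 2 gives the (4aS,10aS) series (otherwise the (S)-ligand is used, nothing else changes), and its ee (about 90%) is raised by recrystallising acid 10, which adds no step.

Locants follow labdane numbering; ring C locants follow podocarpane numbering (podocarpane C14 = labdane C17). The target is the normal-series labdane (5S,9R,10S; 13E).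

## Route

Step 1
Reactants: 1 m-xylene; 2 geranyl chloride
Product: 4 1-[(3E)-4,8-dimethylnona-3,7-dien-1-yl]-3-methylbenzene, via 3-methylbenzyllithium 3 (not isolated)
Conditions: n-BuLi, TMEDA, 1 (5 equiv, neat), 25 °C; then 2, THF, −78 → 0 °C
Reagents that add atoms: none
Why: Lateral (benzylic) lithiation of m-xylene by n-BuLi·TMEDA followed by SN2 alkylation with the primary allylic chloride; excess 1 suppresses dilithiation and the E olefin of 2 is carried through unchanged (no stereocentre is formed).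

Step 2
Reactants: 4
Product: 5 (4aS,10aS)-1,1,4a,7-tetramethyl-1,2,3,4,4a,9,10,10a-octahydrophenanthrene (13-methylpodocarpa-8,11,13-triene)
Conditions: (R)-3,3'-dichloro-BINOL·SbCl5 (1:1, 0.5 equiv), CH2Cl2, −78 °C
Reagents that add atoms: none
Why: Enantioselective proton-initiated cation–olefin bicyclisation (chiral Brønsted acid activated by SbCl5): the chiral proton donor selects the face of the terminal olefin, chair–chair folding of the E-trisubstituted olefin gives the trans ring fusion (5α-H, 10β-CH3), and the cation is captured para to the arene methyl in a Friedel–Crafts closure.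

Step 3
Reactants: 5
Product: 7 (4aS,4bR,10aS)-1,1,4a,7-tetramethyl-1,2,3,4,4a,4b,5,6,10,10a-decahydrophenanthrene (13-methylpodocarpa-7,13-diene), via 13-methylpodocarpa-8,12-diene 6 (not isolated)
Conditions: Li, NH3(l)/THF, EtOH, −33 °C; then conc. HCl, EtOH, reflux
Reagents that add atoms: none
Why: Birch reduction of the 1,2,4-trialkylbenzene protonates the only unsubstituted para pair (C11/C14) to give the 8,12-diene, and acid then equilibrates it, as in the abietic acid series, to the most stable heteroannular 7,13-diene; C9 is protonated from the α face anti to the axial C10 methyl, so 9α-H (side chain β) is set under thermodynamic control.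

Step 4
Reactants: 7
Product: 9 (1R,4aS,8aS)-5,5,8a-trimethyl-1-(3-oxobutyl)-1,4,4a,5,6,7,8,8a-octahydronaphthalene-2-carbaldehyde, via 13-methylpodocarp-7-ene-13β,14β-diol 8 (not isolated)
Conditions: OsO4 (2 mol %), NaIO4 (4 equiv), 2,6-lutidine, dioxane/H2O (3:1), 0 → 23 °C
Reagents that add atoms: osmium tetroxide, O=[Os](=O)(=O)=O; sodium periodate, [Na+].[O-]I(=O)(=O)=O
Why: Lemieux–Johnson oxidation (catalytic osmylation, then periodate glycol cleavage): the exposed C13=C14 terminus of the diene should be dihydroxylated before the ring-fusion C7=C8 bond (the preference I recall for abietate-type dienes), either diol face gives the same product, and cleavage leaves C7=C8 as a deactivated enal with C5, C9 and C10 untouched.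

Step 5
Reactants: 9
Product: 10 (1R,4aS,8aS)-5,5,8a-trimethyl-1-(3-oxobutyl)-1,4,4a,5,6,7,8,8a-octahydronaphthalene-2-carboxylic acid
Conditions: NaClO2, NaH2PO4, 2-methyl-2-butene, t-BuOH/H2O, 23 °C
Reagents that add atoms: sodium chlorite, [Na+].[O-]Cl=O
Why: Pinnick oxidation is selective for the aldehyde; the hypochlorous acid by-product is scavenged, so the trisubstituted olefin and the ketone survive.

Step 6
Reactants: 10; 11 triethyl phosphonoacetate
Product: 12 (1R,4aS,8aS)-1-[(3E)-5-ethoxy-3-methyl-5-oxopent-3-en-1-yl]-5,5,8a-trimethyl-1,4,4a,5,6,7,8,8a-octahydronaphthalene-2-carboxylic acid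
Conditions: 11 (2 equiv), NaH (3.2 equiv), THF, 0 → 50 °C; aq. HCl; SiO2
Reagents that add atoms: triethyl phosphonoacetate, CCOC(=O)CP(=O)(OCC)OCC
Why: Horner–Wadsworth–Emmons olefination of the methyl ketone (the carboxylate of 10 is inert) places the ester trans to the larger CH2 chain, about 5:1 E:Z expected, which sets the 13E geometry once the minor Z isomer is removed by chromatography.

Step 7
Reactants: 12
Product: 13 (1R,4aS,8aS)-1-[(3E)-5-hydroxy-3-methylpent-3-en-1-yl]-5,5,8a-trimethyl-1,4,4a,5,6,7,8,8a-octahydronaphthalene-2-carboxylic acid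
Conditions: i-Bu2AlH (4 equiv), CH2Cl2, −78 °C; aq. KNaC4H4O6, then pH 3
Reagents that add atoms: none
Why: i-Bu2AlH reduces the conjugated ethyl ester 1,2 to the allylic alcohol, while the ring acid, held as its aluminium carboxylate, is not reduced at −78 °C.

Step 8
Reactants: 13; 14 acetic anhydride
Product: 15 (1R,4aS,8aS)-1-[(3E)-5-acetoxy-3-methylpent-3-en-1-yl]-5,5,8a-trimethyl-1,4,4a,5,6,7,8,8a-octahydronaphthalene-2-carboxylic acid
Conditions: Ac2O (1.5 equiv), pyridine, 0 → 23 °C; then H2O
Reagents that add atoms: acetic anhydride, CC(=O)OC(C)=O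
Why: O-acylation of the primary allylic alcohol; a mixed anhydride at the hindered conjugated acid, if formed, is hydrolysed in the aqueous pyridine work-up.

## Compound list

1 | m-xylene (1,3-dimethylbenzene) | Cc1cccc(C)c1 | starting material
2 | geranyl chloride, (2E)-1-chloro-3,7-dimethylocta-2,6-diene | CC(C)=CCC/C(C)=C/CCl | starting material
3 | 3-methylbenzyllithium | [Li]Cc1cccc(C)c1 | intermediate
4 | 1-[(3E)-4,8-dimethylnona-3,7-dien-1-yl]-3-methylbenzene | Cc1cccc(CC/C=C(\C)CCC=C(C)C)c1 | intermediate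
5 | (4aS,10aS)-1,1,4a,7-tetramethyl-1,2,3,4,4a,9,10,10a-octahydrophenanthrene (13-methylpodocarpa-8,11,13-triene; 5α-H, 10β-CH3) | Cc1ccc2c(c1)CC[C@H]1C(C)(C)CCC[C@]21C | intermediate
6 | (4aS,10aS)-1,1,4a,7-tetramethyl-1,2,3,4,4a,5,8,9,10,10a-decahydrophenanthrene (13-methylpodocarpa-8,12-diene) | CC1=CCC2=C(C1)CC[C@H]1C(C)(C)CCC[C@]21C | intermediate
7 | (4aS,4bR,10aS)-1,1,4a,7-tetramethyl-1,2,3,4,4a,4b,5,6,10,10a-decahydrophenanthrene (13-methylpodocarpa-7,13-diene; 9α-H) | CC1=CC2=CC[C@H]3C(C)(C)CCC[C@]3(C)[C@H]2CC1 | intermediate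
8 | 13-methylpodocarp-7-ene-13β,14β-diol (cis-diol; the α-face cis-diol would give the same product) | C[C@@]1(O)CC[C@H]2C(=CC[C@H]3C(C)(C)CCC[C@]23C)[C@@H]1O | intermediate
9 | (1R,4aS,8aS)-5,5,8a-trimethyl-1-(3-oxobutyl)-1,4,4a,5,6,7,8,8a-octahydronaphthalene-2-carbaldehyde | CC(=O)CC[C@H]1C(C=O)=CC[C@H]2C(C)(C)CCC[C@]12C | intermediate
10 | (1R,4aS,8aS)-5,5,8a-trimethyl-1-(3-oxobutyl)-1,4,4a,5,6,7,8,8a-octahydronaphthalene-2-carboxylic acid | CC(=O)CC[C@H]1C(C(=O)O)=CC[C@H]2C(C)(C)CCC[C@]12C | intermediate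
11 | triethyl phosphonoacetate | CCOC(=O)CP(=O)(OCC)OCC | starting material
12 | (1R,4aS,8aS)-1-[(3E)-5-ethoxy-3-methyl-5-oxopent-3-en-1-yl]-5,5,8a-trimethyl-1,4,4a,5,6,7,8,8a-octahydronaphthalene-2-carboxylic acid | CCOC(=O)/C=C(\C)CC[C@H]1C(C(=O)O)=CC[C@H]2C(C)(C)CCC[C@]12C | intermediate
13 | (1R,4aS,8aS)-1-[(3E)-5-hydroxy-3-methylpent-3-en-1-yl]-5,5,8a-trimethyl-1,4,4a,5,6,7,8,8a-octahydronaphthalene-2-carboxylic acid | OC/C=C(\C)CC[C@H]1C(C(=O)O)=CC[C@H]2C(C)(C)CCC[C@]12C | intermediate
14 | acetic anhydride | CC(=O)OC(C)=O | starting material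
15 | (1R,4aS,8aS)-1-[(3E)-5-acetoxy-3-methylpent-3-en-1-yl]-5,5,8a-trimethyl-1,4,4a,5,6,7,8,8a-octahydronaphthalene-2-carboxylic acid, (13E)-15-acetoxylabda-7,13-dien-17-oic acid | CC(=O)OC/C=C(\C)CC[C@H]1C(C(=O)O)=CC[C@H]2C(C)(C)CCC[C@]12C | target

## Summary

Total steps: 8. Longest linear sequence: 8 (1 → 15; 2, 11 and 14 are purchased).

Steps most likely to fail:

**Step 3 (Birch reduction of a hindered trialkylbenzene and equilibration to one diene).** The fallback sets out from 2 and comes back at 7, with an anisole ring as the terminator so that the dearomatisation is easy and regiodefined.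
- Commercial 3-methoxybenzylmagnesium chloride is coupled with 2 (Li2CuCl4 cat., THF) to give 1-[(3E)-4,8-dimethylnona-3,7-dien-1-yl]-3-methoxybenzene F2.
- The step 2 conditions close it para to the methoxy group to 13-methoxypodocarpa-8,11,13-triene F3.
- Li/NH3/t-BuOH gives the enol ether 13-methoxypodocarpa-8,12-diene F4.
- Aqueous HCl hydrolyses it to podocarp-8-en-13-one F5, which conjugates in the same medium to podocarp-8(14)-en-13-one F6 (9α-H).
- MeLi adds 1,2 to give 13-methylpodocarp-8(14)-en-13-ol F7.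
- TsOH in hot benzene dehydrates and equilibrates F7 to 7.

**Step 4 (which olefin of the diene is cleaved).** The fallback sets out from 7 and comes back at 9, replacing osmylation by electrophilic oxygen transfer. mCPBA (1 equiv, NaHCO3, CH2Cl2, −20 °C) epoxidises the more accessible diene terminus to 13β,14β-epoxy-13-methylpodocarp-7-ene F8, and H5IO6 in aqueous THF opens and cleaves the epoxide to 9.

**Step 2 (enantioselectivity and completeness of the proton-initiated cyclisation).** The fallback sets out from 4 and comes back at 7, with a halonium in place of the proton. N-Iodosuccinimide with a stoichiometric chiral binaphthol-derived phosphoramidite promoter (toluene, −40 °C) gives 3β-iodo-13-methylpodocarpa-8,11,13-triene F1. The iodine is a traceless handle: under the step 3 conditions Li/NH3 cleaves the C–I bond while reducing the arene, and the acid stage then delivers 7.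

## Further compounds

F1 | step 2 | (2S,4aS,10aR)-2-iodo-1,1,4a,7-tetramethyl-1,2,3,4,4a,9,10,10a-octahydrophenanthrene (3β-iodo-13-methylpodocarpa-8,11,13-triene) | Cc1ccc2c(c1)CC[C@H]1C(C)(C)[C@@H](I)CC[C@]21C
F2 | step 3 | 1-[(3E)-4,8-dimethylnona-3,7-dien-1-yl]-3-methoxybenzene | COc1cccc(CC/C=C(\C)CCC=C(C)C)c1
F3 | step 3 | (4aS,10aS)-7-methoxy-1,1,4a-trimethyl-1,2,3,4,4a,9,10,10a-octahydrophenanthrene (13-methoxypodocarpa-8,11,13-triene) | COc1ccc2c(c1)CC[C@H]1C(C)(C)CCC[C@]21C
F4 | step 3 | 13-methoxypodocarpa-8,12-diene (5α-H, 10β-CH3) | COC1=CCC2=C(C1)CC[C@H]1C(C)(C)CCC[C@]21C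
F5 | step 3 | podocarp-8-en-13-one (5α-H, 10β-CH3) | O=C1CCC2=C(C1)CC[C@H]1C(C)(C)CCC[C@]21C
F6 | step 3 | podocarp-8(14)-en-13-one (5α-H, 9α-H, 10β-CH3) | O=C1C=C2CC[C@H]3C(C)(C)CCC[C@]3(C)[C@H]2CC1
F7 | step 3 | 13-methylpodocarp-8(14)-en-13-ol (C13 epimers; 5α-H, 9α-H, 10β-CH3) | CC1(O)C=C2CC[C@H]3C(C)(C)CCC[C@]3(C)[C@H]2CC1
F8 | step 4 | 13β,14β-epoxy-13-methylpodocarp-7-ene (5α-H, 9α-H, 10β-CH3) | C[C@@]12CC[C@H]3C(=CC[C@H]4C(C)(C)CCC[C@]34C)[C@@H]1O2
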